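**Retrosynthetic overview**

1. The target comes from its tetramethyl ether by BBr3. Ring D of that ether comes from a 4-nitro arene; the nitro group is a handle left by the ring synthesis and is removed by reduction, diazotisation and hydrodediazoniation.
2. Key disconnection: ring D (CH2 bridge on C1, hydroxyls on C2 and C3) is cut at C5–C6 and C6–C1 into nitromethane and a 2-(2-arylethyl)-3-methoxy-4H-pyran-4-one. The feature used is that C1(CH2)–C2(O)–C3(O) of ring D is the same sequence as C2(CH3)–C3(OH)–C4(=O) of maltol, whose methyl group becomes the bridge carbon on ring D.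
3. The CH2–CH2 bond of the ring C/ring D bridge comes from the lithium dienolate of O-methylmaltol and the ring C benzylic bromide.
4. Rings A, B and C are bought as arenes: the ring C–O–ring B ether by SNAr on 4-fluorobenzaldehyde, the ring A/ring B bridge by Horner–Wadsworth–Emmons olefination and hydrogenation.
5. Order of ring formation: only ring D is built (step 8); the target has no stereocentre.

Key step: step 8

Assumption: the ring C unit is bought as methyl 3-hydroxy-4-methoxybenzoate (the ester of isovanillic acid) rather than isovanillin, so that only one aldehyde is present at the olefination.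
Abbreviation: Ar = 4-methoxy-3-{4-[2-(3-methoxyphenyl)ethyl]phenoxy}phenyl (rings C, B and A). Pyranone atoms are numbered O1, C2 (side chain), C3 (OMe), C4 (C=O), C5, C6.

**Route**

Step 1
Reactants: 1 methyl 3-hydroxy-4-methoxybenzoate; 2 4-fluorobenzaldehyde
Product: 3 methyl 3-(4-formylphenoxy)-4-methoxybenzoate
Conditions: K2CO3, dry DMF, 140 °C
Reagents that add atoms: none
Why: Nucleophilic aromatic substitution (addition–elimination) in which the potassium phenoxide of 1 displaces fluoride from the ring activated by the para formyl group, joining rings C and B while the ester keeps the ring C carbon distinct from the ring B aldehyde.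

Step 2
Reactants: 3 methyl 3-(4-formylphenoxy)-4-methoxybenzoate; 4 diethyl (3-methoxybenzyl)phosphonate
Product: 6 methyl 4-methoxy-3-{4-[(E)-2-(3-methoxyphenyl)ethenyl]phenoxy}benzoate, via sodium phosphonate carbanion 5 (not isolated)
Conditions: NaH, THF, 0 °C; then 3, 0 °C to rt
Reagents that add atoms: none
Why: Horner–Wadsworth–Emmons olefination in which carbanion 5 adds to the aldehyde of 3, far more electrophilic than the methyl ester, and elimination of diethyl phosphate should give mainly the E-stilbene, whose geometry is erased in step 3.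

Step 3
Reactants: 6 methyl 4-methoxy-3-{4-[(E)-2-(3-methoxyphenyl)ethenyl]phenoxy}benzoate
Product: 7 methyl 4-methoxy-3-{4-[2-(3-methoxyphenyl)ethyl]phenoxy}benzoate
Conditions: H2 (1 atm), 10% Pd/C, EtOAc, rt
Reagents that add atoms: none
Why: Heterogeneous catalytic hydrogenation saturates the stilbene C=C at ambient pressure, while the ester, the diaryl ether and the methyl ethers are inert under these conditions.

Step 4
Reactants: 7 methyl 4-methoxy-3-{4-[2-(3-methoxyphenyl)ethyl]phenoxy}benzoate
Product: 8 (4-methoxy-3-{4-[2-(3-methoxyphenyl)ethyl]phenoxy}phenyl)methanol (Ar-CH2OH)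
Conditions: LiAlH4, THF, 0 °C; then H2O, aq. NaOH
Reagents that add atoms: none
Why: Hydride reduction of the aryl ester to the primary benzylic alcohol with LiAlH4, no other reducible group being present.

Step 5
Reactants: 8 (4-methoxy-3-{4-[2-(3-methoxyphenyl)ethyl]phenoxy}phenyl)methanol
Product: 9 4-(bromomethyl)-1-methoxy-2-{4-[2-(3-methoxyphenyl)ethyl]phenoxy}benzene (Ar-CH2Br)
Conditions: PBr3, CH2Cl2, 0 °C
Reagents that add atoms: phosphorus tribromide BrP(Br)Br
Why: Conversion of the benzylic alcohol into the bromide through its phosphite ester and SN2 displacement by bromide; the electron-rich bromide ionises easily and should be used without chromatography.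

Step 6
Reactants: 10 maltol (3-hydroxy-2-methyl-4H-pyran-4-one)
Product: 11 3-methoxy-2-methyl-4H-pyran-4-one
Conditions: MeI, K2CO3, acetone, reflux
Reagents that add atoms: iodomethane CI
Why: Williamson-type O-methylation of the acidic enolic hydroxyl of maltol, which masks the oxygen that becomes the C2 oxygen of ring D.

Step 7
Reactants: 11 3-methoxy-2-methyl-4H-pyran-4-one; 9 4-(bromomethyl)-1-methoxy-2-{4-[2-(3-methoxyphenyl)ethyl]phenoxy}benzene
Product: 13 2-(2-Ar-ethyl)-3-methoxy-4H-pyran-4-one, via lithium dienolate 12 (not isolated)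
Conditions: LiN(SiMe3)2, THF, −78 °C; then 9, −78 to −20 °C
Reagents that add atoms: none
Why: Lateral (vinylogous) deprotonation of the 2-methyl group gives the cross-conjugated dienolate 12, which is alkylated at its exocyclic carbon by the benzylic bromide in an SN2 reaction because only that site restores the pyranone; 11 is used in excess (1.5 equiv) over 9 to suppress a second alkylation.

Step 8
Reactants: 13 2-(2-Ar-ethyl)-3-methoxy-4H-pyran-4-one; 14 nitromethane
Product: 18 3-(2-Ar-ethyl)-2-methoxy-4-nitrophenol, via conjugate adduct 15 (not isolated), via ring-opened enolate 16 (not isolated), via potassium nitrophenolate 17 (not isolated)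
Conditions: KOC(CH3)3 (3 equiv), 14 (5 equiv), (CH3)3COH/THF, rt to 80 °C; then aq. HCl
Reagents that add atoms: none
Why: Proposed new method: the nitronate formed from 14 adds in a conjugate sense to the unsubstituted C6 of the vinylogous ester in 13 to give the 2H-pyran-4-olate 15, and the enolate then expels the ring oxygen (beta-elimination, equally a six-electron electrocyclic opening) to give 16, the enolate of a 2-methoxy-1,3-diketone carrying a 3-nitroprop-1-enyl chain. The CH2NO2 carbon of 16 keeps an acidic hydrogen and is conjugated through C5=C6 with the C4 ketone, so the alkene can equilibrate to the Z geometry before this carbon attacks the former C2 ketone; ring D closes in a 6-(enolexo)-exo-trig aldol addition, and loss of water with tautomerisation gives the aromatic nitrophenolate 17, an irreversible sink that pulls the earlier equilibria forward. The closest known reaction type is the conversion of 2,6-dialkyl-4H-pyran-4-ones into 4-nitrophenols by nitromethane and KOC(CH3)3, together with the related conversion of pyrylium salts into nitroarenes; a 3-alkoxy-2-alkylpyranone with an unsubstituted C6 has not been used in it. No stereocentre is made, since the one at C6 of 15 is lost on ring opening. The step needs carbon–carbon bond formation at a ring terminus in preference to deprotonation of the side-chain CH2 next to C2 or 1,2-addition at C4: the excess of the more acidic nitromethane keeps free tert-butoxide low, both side processes are reversible and unproductive, C6 is unhindered, and attack at C2 would lead to the same arene since the nitromethane carbon finally bridges both termini. Because five ring carbons and both oxygens are carried over from maltol in their original sequence, the alkyl–oxygen–oxygen arrangement of ring D is fixed by the starting material.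

Step 9
Reactants: 18 3-(2-Ar-ethyl)-2-methoxy-4-nitrophenol
Product: 19 3-(2-Ar-ethyl)-1,2-dimethoxy-4-nitrobenzene
Conditions: MeI, K2CO3, DMF, rt
Reagents that add atoms: iodomethane CI
Why: Williamson O-methylation of the para-nitrophenoxide, which avoids a para-aminophenol in step 10 and a quinone diazide in step 11.

Step 10
Reactants: 19 3-(2-Ar-ethyl)-1,2-dimethoxy-4-nitrobenzene
Product: 20 2-(2-Ar-ethyl)-3,4-dimethoxyaniline
Conditions: H2 (1 atm), 10% Pd/C, EtOAc/EtOH, rt
Reagents that add atoms: none
Why: Catalytic hydrogenation of the aryl nitro group to the aniline over Pd/C; the molecule holds no benzylic heteroatom or halogen that could be hydrogenolysed.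

Step 11
Reactants: 20 2-(2-Ar-ethyl)-3,4-dimethoxyaniline
Product: 22 1-(2-Ar-ethyl)-2,3-dimethoxybenzene, via arenediazonium chloride 21 (not isolated)
Conditions: NaNO2, aq. HCl, THF, 0 °C; then 50% aq. H3PO2 (large excess), 0 °C to rt
Reagents that add atoms: none
Why: Diazotisation followed by hydrodediazoniation with hypophosphorous acid (radical chain in which the aryl radical takes hydrogen from H3PO2), run with a large excess of H3PO2 so that intermolecular hydrogen transfer outruns attack of the aryl radical on ring C.

Step 12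
Reactants: 22 1-(2-Ar-ethyl)-2,3-dimethoxybenzene
Product: 24 3-[2-(4-hydroxy-3-{4-[2-(3-hydroxyphenyl)ethyl]phenoxy}phenyl)ethyl]benzene-1,2-diol (target), via aryl bromoborate 23 (not isolated)
Conditions: BBr3 (8 equiv), CH2Cl2, −78 °C to rt; then H2O
Reagents that add atoms: none
Why: Lewis acid cleavage of aryl methyl ethers, in which BBr3 coordinates each methoxy oxygen and bromide removes the methyl group by SN2 while the diaryl ether is inert because neither of its carbons can be attacked; hydrolysis of the borate esters in 23 frees the four phenols.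

**Compound list**

1 | methyl 3-hydroxy-4-methoxybenzoate | COC(=O)c1ccc(OC)c(O)c1 | starting material
2 | 4-fluorobenzaldehyde | O=Cc1ccc(F)cc1 | starting material
3 | methyl 3-(4-formylphenoxy)-4-methoxybenzoate | COC(=O)c1ccc(OC)c(Oc2ccc(C=O)cc2)c1 | intermediate
4 | diethyl (3-methoxybenzyl)phosphonate | CCOP(=O)(OCC)Cc1cccc(OC)c1 | starting material
5 | sodium salt of the benzylic carbanion of diethyl (3-methoxybenzyl)phosphonate | CCOP(=O)(OCC)[CH-]c1cccc(OC)c1.[Na+] | intermediate
6 | methyl 4-methoxy-3-{4-[(E)-2-(3-methoxyphenyl)ethenyl]phenoxy}benzoate | COC(=O)c1ccc(OC)c(Oc2ccc(/C=C/c3cccc(OC)c3)cc2)c1 | intermediate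
7 | methyl 4-methoxy-3-{4-[2-(3-methoxyphenyl)ethyl]phenoxy}benzoate | COC(=O)c1ccc(OC)c(Oc2ccc(CCc3cccc(OC)c3)cc2)c1 | intermediate
8 | (4-methoxy-3-{4-[2-(3-methoxyphenyl)ethyl]phenoxy}phenyl)methanol | OCc1ccc(OC)c(Oc2ccc(CCc3cccc(OC)c3)cc2)c1 | intermediate
9 | 4-(bromomethyl)-1-methoxy-2-{4-[2-(3-methoxyphenyl)ethyl]phenoxy}benzene | BrCc1ccc(OC)c(Oc2ccc(CCc3cccc(OC)c3)cc2)c1 | intermediate
10 | maltol (3-hydroxy-2-methyl-4H-pyran-4-one) | CC1=C(O)C(=O)C=CO1 | starting material
11 | 3-methoxy-2-methyl-4H-pyran-4-one | CC1=C(OC)C(=O)C=CO1 | intermediate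
12 | lithium 3-methoxy-2-methylidene-2H-pyran-4-olate | C=C1OC=CC([O-])=C1OC.[Li+] | intermediate
13 | 3-methoxy-2-[2-(4-methoxy-3-{4-[2-(3-methoxyphenyl)ethyl]phenoxy}phenyl)ethyl]-4H-pyran-4-one | COc1cccc(CCc2ccc(Oc3cc(CCC4=C(OC)C(=O)C=CO4)ccc3OC)cc2)c1 | intermediate
14 | nitromethane | C[N+](=O)[O-] | starting material
15 | potassium 5-methoxy-6-[2-(4-methoxy-3-{4-[2-(3-methoxyphenyl)ethyl]phenoxy}phenyl)ethyl]-2-(nitromethyl)-2H-pyran-4-olate (racemic) | COc1cccc(CCc2ccc(Oc3cc(CCC4=C(OC)C([O-])=CC(C[N+](=O)[O-])O4)ccc3OC)cc2)c1.[K+] | intermediate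
16 | potassium enolate of (Z)-4-methoxy-1-(4-methoxy-3-{4-[2-(3-methoxyphenyl)ethyl]phenoxy}phenyl)-8-nitrooct-6-ene-3,5-dione | COc1cccc(CCc2ccc(Oc3cc(CCC([O-])=C(OC)C(=O)/C=C\C[N+](=O)[O-])ccc3OC)cc2)c1.[K+] | intermediate
17 | potassium 2-methoxy-3-[2-(4-methoxy-3-{4-[2-(3-methoxyphenyl)ethyl]phenoxy}phenyl)ethyl]-4-nitrophenolate | COc1cccc(CCc2ccc(Oc3cc(CCc4c([N+](=O)[O-])ccc([O-])c4OC)ccc3OC)cc2)c1.[K+] | intermediate
18 | 2-methoxy-3-[2-(4-methoxy-3-{4-[2-(3-methoxyphenyl)ethyl]phenoxy}phenyl)ethyl]-4-nitrophenol | COc1cccc(CCc2ccc(Oc3cc(CCc4c([N+](=O)[O-])ccc(O)c4OC)ccc3OC)cc2)c1 | intermediate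
19 | 1,2-dimethoxy-3-[2-(4-methoxy-3-{4-[2-(3-methoxyphenyl)ethyl]phenoxy}phenyl)ethyl]-4-nitrobenzene | COc1cccc(CCc2ccc(Oc3cc(CCc4c([N+](=O)[O-])ccc(OC)c4OC)ccc3OC)cc2)c1 | intermediate
20 | 3,4-dimethoxy-2-[2-(4-methoxy-3-{4-[2-(3-methoxyphenyl)ethyl]phenoxy}phenyl)ethyl]aniline | COc1cccc(CCc2ccc(Oc3cc(CCc4c(N)ccc(OC)c4OC)ccc3OC)cc2)c1 | intermediate
21 | 3,4-dimethoxy-2-[2-(4-methoxy-3-{4-[2-(3-methoxyphenyl)ethyl]phenoxy}phenyl)ethyl]benzenediazonium chloride | COc1cccc(CCc2ccc(Oc3cc(CCc4c([N+]#N)ccc(OC)c4OC)ccc3OC)cc2)c1.[Cl-] | intermediate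
22 | 1,2-dimethoxy-3-[2-(4-methoxy-3-{4-[2-(3-methoxyphenyl)ethyl]phenoxy}phenyl)ethyl]benzene | COc1cccc(CCc2ccc(Oc3cc(CCc4cccc(OC)c4OC)ccc3OC)cc2)c1 | intermediate
23 | bromoborate ester of the target (ring D catechol as the 2-bromo-1,3,2-benzodioxaborole; ring A and ring C oxygens as O-BBr2) | BrB(Br)Oc1cccc(CCc2ccc(Oc3cc(CCc4cccc5OB(Br)Oc45)ccc3OB(Br)Br)cc2)c1 | intermediate
24 | 3-[2-(4-hydroxy-3-{4-[2-(3-hydroxyphenyl)ethyl]phenoxy}phenyl)ethyl]benzene-1,2-diol | Oc1cccc(CCc2ccc(Oc3cc(CCc4cccc(O)c4O)ccc3O)cc2)c1 | target

**Summary**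

Total step count: 12.
Longest linear sequence: 11 steps (steps 1 to 5 and 7 to 12, from compound 1); step 6 is a one-step branch from maltol.

**Steps most likely to fail**

Step 8 (carries the label).
- What may go wrong: the nitronate may not add to the ring carbon, since the 3-methoxy and 2-alkyl groups make this pyranone a weaker acceptor than the 2,6-dialkyl cases. The side-chain CH2 may instead be deprotonated, leading to self-condensation. The open-chain enolate may also fragment by retro-Claisen cleavage before the aldol closure.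
- Fallback (known chemistry, abandons the pyranone route to ring D): it sets out from bromide 9 and comes back at compound 22. Bromide 9 should be heated with triethyl phosphite (neat, 130 °C, Michaelis–Arbuzov reaction) to give diethyl (4-methoxy-3-{4-[2-(3-methoxyphenyl)ethyl]phenoxy}benzyl)phosphonate F1. F1 should then be condensed under Horner–Wadsworth–Emmons conditions (NaH, THF, 0 °C to rt) with commercial 2,3-dimethoxybenzaldehyde (COc1cccc(C=O)c1OC), which already holds the ring D oxygen pattern, to give 1,2-dimethoxy-3-[(E)-2-(4-methoxy-3-{4-[2-(3-methoxyphenyl)ethyl]phenoxy}phenyl)ethenyl]benzene F2. Hydrogenation of F2 (H2, 10% Pd/C, EtOAc) should give 22, and the route resumes at step 12.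

Step 7.
- What may go wrong: a second alkylation at the newly formed and still acidic CH2 of the product by remaining dienolate, proton transfer that quenches the dienolate, or ionisation and decomposition of the para-methoxybenzylic bromide before it is attacked.
- Fallback (an aldehyde electrophile that cannot over-react): it sets out from alcohol 8 and comes back at compound 13. Alcohol 8 should be oxidised with MnO2 (CH2Cl2, rt) to 4-methoxy-3-{4-[2-(3-methoxyphenyl)ethyl]phenoxy}benzaldehyde F3. Dienolate 12 (from 11 and LiN(SiMe3)2, THF, −78 °C) should add to F3 in a vinylogous aldol reaction to give racemic 2-[2-hydroxy-2-(4-methoxy-3-{4-[2-(3-methoxyphenyl)ethyl]phenoxy}phenyl)ethyl]-3-methoxy-4H-pyran-4-one F4. Ionic hydrogenation of F4 (Et3SiH, CF3CO2H, CH2Cl2, 0 °C) should remove the benzylic hydroxyl through the para-methoxy-stabilised benzylic cation and give 13.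

Step 11.
- What may go wrong: the aryl radical or cation released from the diazonium group sits ortho to the two-carbon bridge and may close onto ring C (Pschorr-type arylation to a 9,10-dihydrophenanthrene) faster than it is reduced. The diazonium ion may also couple with unreacted electron-rich aniline.
- Fallback (no diazonium ion and no free aryl radical): it sets out from nitroarene 19 and comes back at compound 22. The nitro group should be removed directly by palladium-catalysed reductive denitration (Pd(acac)2, BrettPhos, K3PO4, 2-propanol, 1,4-dioxane, 130 °C). The Ar–NO2 bond adds oxidatively to zerovalent palladium, nitrite is exchanged for isopropoxide, and beta-hydride elimination followed by C–H reductive elimination gives 22. No new compound is made on this way (F0), and steps 10 and 11 are skipped.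

**Further compounds**

F1 | step 8 | diethyl (4-methoxy-3-{4-[2-(3-methoxyphenyl)ethyl]phenoxy}benzyl)phosphonate | CCOP(=O)(OCC)Cc1ccc(OC)c(Oc2ccc(CCc3cccc(OC)c3)cc2)c1
F2 | step 8 | 1,2-dimethoxy-3-[(E)-2-(4-methoxy-3-{4-[2-(3-methoxyphenyl)ethyl]phenoxy}phenyl)ethenyl]benzene | COc1cccc(CCc2ccc(Oc3cc(/C=C/c4cccc(OC)c4OC)ccc3OC)cc2)c1
F3 | step 7 | 4-methoxy-3-{4-[2-(3-methoxyphenyl)ethyl]phenoxy}benzaldehyde | O=Cc1ccc(OC)c(Oc2ccc(CCc3cccc(OC)c3)cc2)c1
F4 | step 7 | 2-[2-hydroxy-2-(4-methoxy-3-{4-[2-(3-methoxyphenyl)ethyl]phenoxy}phenyl)ethyl]-3-methoxy-4H-pyran-4-one (racemic) | COc1cccc(CCc2ccc(Oc3cc(C(O)CC4=C(OC)C(=O)C=CO4)ccc3OC)cc2)c1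
F0 | step 11 | none | none
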